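## Retrosynthetic overview

1. Target ⇐ trans-diaxial methanolysis at C4' of a cis-3',4'-epoxy alcohol ⇐ OH-directed epoxidation of a 1'-hydroxycyclohex-3'-enyl triol.
2. That triol ⇐ one LiAlH4 operation (both esters reduced, C1'–C6' epoxide opened at C6') ⇐ catalyst-controlled epoxidation of the trisubstituted alkene of a skipped 1,4-diene.
3. trans-Dihydrobenzofuran ⇐ Mitsunobu O1–C2 closure (inversion) of an anti-aldol adduct of an arylacetate (methyl dihydroferulate + glyoxylate) with cyclohexa-1,4-diene-1-carbaldehyde.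
4. The dienyl aldehyde, which supplies all six cyclohexane carbons, ⇐ Birch dearomatisation of benzyl alcohol (key step).
5. Ring order: the carbocycle exists from the start (benzene → 1,4-diene → cyclohexane); the dihydrofuran is closed at step 6; two oxiranes are transient.

Assumption: compounds 1, 4 and 5, Ipc2BOTf (either antipode, from α-pinene) and the ent-Shi ketone (from L-sorbose) are taken as commercially available. The route has not been run; it uses no protecting groups.

## Route

**Step 1**
Reactants: 1 benzyl alcohol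
Product: 2 (cyclohexa-1,4-dien-1-yl)methanol
Conditions: n-BuLi (1 equiv), THF, −78 °C; then Li, NH3(l), t-BuOH, −78 °C; isoprene, then NH4Cl
Reagents that add atoms: none
Why: Birch reduction of a donor-substituted arene gives the 1-substituted 1,4-diene, and the pre-formed lithium alkoxide suppresses benzylic C–O hydrogenolysis; the product carries two chemically distinct alkenes (trisubstituted C1'=C6', cis-disubstituted C3'=C4').

**Step 2**
Reactants: 2
Product: 3 cyclohexa-1,4-diene-1-carbaldehyde
Conditions: Dess–Martin periodinane, NaHCO3, CH2Cl2, 0 °C; used crude and cold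
Reagents that add atoms: none
Why: Dess–Martin oxidation of the allylic alcohol under buffered, non-acidic conditions avoids isomerisation or aromatisation of the skipped diene.

**Step 3**
Reactants: 4 methyl 3-(4-hydroxy-3-methoxyphenyl)propanoate; 5 methyl glyoxylate
Product: 6 methyl 2-hydroxy-2-[2-hydroxy-3-methoxy-5-(3-methoxy-3-oxopropyl)phenyl]acetate (racemic)
Conditions: TiCl4 (1 equiv), CH2Cl2, −30 → 0 °C
Reagents that add atoms: none (both partners are listed reactants)
Why: Titanium-phenoxide-templated ortho-selective Friedel–Crafts hydroxyalkylation; the para position is blocked and only one ortho position is free.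

**Step 4**
Reactants: 6
Product: 7 methyl 2-[2-hydroxy-3-methoxy-5-(3-methoxy-3-oxopropyl)phenyl]acetate
Conditions: H2 (3 atm), 10% Pd/C, MeOH, cat. H2SO4, 40 °C
Reagents that add atoms: none
Why: Acid-assisted hydrogenolysis of the electron-rich benzylic C–OH (as in hydroxymandelic → hydroxyphenylacetic acid); MeOH/H+ keeps both esters as methyl esters and re-opens any benzofuranone.

**Step 5**
Reactants: 7; 3
Product: 8 methyl (2S,3R)-3-(cyclohexa-1,4-dien-1-yl)-3-hydroxy-2-[2-hydroxy-3-methoxy-5-(3-methoxy-3-oxopropyl)phenyl]propanoate (anti)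
Conditions: Ipc2BOTf (2.3 equiv; the antipode that gives the 3R carbinol, to be confirmed on a model), i-Pr2NEt, CH2Cl2, −78 °C; then 3, −78 °C; pH 7 buffer/MeOH, diethanolamine work-up
Reagents that add atoms: none
Why: Reagent-controlled boron aldol of a methyl arylacetate (kinetic E-enolate, Zimmerman–Traxler chair) sets C2 and C3 anti in one step; the first equivalent of boron masks ArOH as ArO–BIpc2, and the less acidic side-chain ester is not enolised.

**Step 6**
Reactants: 8
Product: 9 methyl (2S,3S)-2-(cyclohexa-1,4-dien-1-yl)-7-methoxy-5-(3-methoxy-3-oxopropyl)-2,3-dihydro-1-benzofuran-3-carboxylate (2,3-trans)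
Conditions: PPh3, DIAD, THF (0.02 M), 0 °C → rt
Reagents that add atoms: none
Why: Intramolecular Mitsunobu etherification (5-exo-tet SN2 by the phenol) inverts C2, turning the anti-aldol into the 2,3-trans-dihydrobenzofuran.

**Step 7**
Reactants: 9
Product: 10 methyl (2S,3S)-7-methoxy-5-(3-methoxy-3-oxopropyl)-2-[(1R,6S)-7-oxabicyclo[4.1.0]hept-3-en-1-yl]-2,3-dihydro-1-benzofuran-3-carboxylate
Conditions: ent-Shi ketone (30 mol %), Oxone, K2CO3, Bu4NHSO4, MeCN/DMM–aq. borate buffer (pH 10.5), 0 °C
Reagents that add atoms: Oxone (potassium peroxymonosulfate), [K+].[O-]S(=O)(=O)OO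
Why: Shi asymmetric epoxidation selects the trisubstituted C1'=C6' alkene over the cis-disubstituted C3'=C4' alkene and sets C1'; the ent-ketone is required because the D-fructose ketone gives (R,R)-1-phenylcyclohexene oxide and the mirror-image sense is needed, which also matches the expected substrate bias (attack anti to C3).

**Step 8**
Reactants: 10
Product: 11 (1S)-1-[(2S,3R)-3-(hydroxymethyl)-5-(3-hydroxypropyl)-7-methoxy-2,3-dihydro-1-benzofuran-2-yl]cyclohex-3-en-1-ol
Conditions: LiAlH4 (excess), THF, 0 °C → reflux; Fieser work-up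
Reagents that add atoms: none
Why: Hydride reduces both methyl esters and opens the trisubstituted epoxide by SN2 attack at the less substituted C6', leaving C1' untouched and revealing the tertiary alcohol, the C3 hydroxymethyl and the hydroxypropyl chain together.

**Step 9**
Reactants: 11
Product: 12 (1S,3S,6R)-3-[(2S,3R)-3-(hydroxymethyl)-5-(3-hydroxypropyl)-7-methoxy-2,3-dihydro-1-benzofuran-2-yl]-7-oxabicyclo[4.1.0]heptan-3-ol (epoxide cis to the tertiary OH)
Conditions: VO(acac)2 (10 mol %), t-BuOOH (1.5 equiv), CH2Cl2, 0 °C → rt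
Reagents that add atoms: tert-butyl hydroperoxide, CC(C)(C)OO
Why: Vanadium-catalysed hydroxyl-directed epoxidation of a cyclic homoallylic alcohol delivers oxygen syn to the C1'–OH; the primary alcohols are too remote to direct.

**Step 10**
Reactants: 12
Product: 13 (1S,3S,4S)-1-[(2S,3R)-3-(hydroxymethyl)-5-(3-hydroxypropyl)-7-methoxy-2,3-dihydro-1-benzofuran-2-yl]-4-methoxycyclohexane-1,3-diol
Conditions: CSA (10 mol %), MeOH, 0 °C → rt
Reagents that add atoms: methanol, CO
Why: Acid-catalysed epoxide methanolysis under Fürst–Plattner (trans-diaxial) control: with the large C1' substituent equatorial, only attack at C4' gives a chair-like diaxial opening, so C3'–OH ends cis to C1'–OH and trans to C4'–OMe.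

## Compound list

1 | benzyl alcohol | OCc1ccccc1 | starting material
2 | (cyclohexa-1,4-dien-1-yl)methanol | OCC1=CCC=CC1 | intermediate
3 | cyclohexa-1,4-diene-1-carbaldehyde | O=CC1=CCC=CC1 | intermediate
4 | methyl 3-(4-hydroxy-3-methoxyphenyl)propanoate | COC(=O)CCc1ccc(O)c(OC)c1 | starting material
5 | methyl glyoxylate | COC(=O)C=O | starting material
6 | methyl 2-hydroxy-2-[2-hydroxy-3-methoxy-5-(3-methoxy-3-oxopropyl)phenyl]acetate (racemic) | COC(=O)CCc1cc(OC)c(O)c(C(O)C(=O)OC)c1 | intermediate
7 | methyl 2-[2-hydroxy-3-methoxy-5-(3-methoxy-3-oxopropyl)phenyl]acetate | COC(=O)CCc1cc(OC)c(O)c(CC(=O)OC)c1 | intermediate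
8 | methyl (2S,3R)-3-(cyclohexa-1,4-dien-1-yl)-3-hydroxy-2-[2-hydroxy-3-methoxy-5-(3-methoxy-3-oxopropyl)phenyl]propanoate | O[C@@H](C1=CCC=CC1)[C@H](c1cc(CCC(=O)OC)cc(OC)c1O)C(=O)OC | intermediate
9 | methyl (2S,3S)-2-(cyclohexa-1,4-dien-1-yl)-7-methoxy-5-(3-methoxy-3-oxopropyl)-2,3-dihydro-1-benzofuran-3-carboxylate | COc1cc(CCC(=O)OC)cc2c1O[C@H](C1=CCC=CC1)[C@H]2C(=O)OC | intermediate
10 | methyl (2S,3S)-7-methoxy-5-(3-methoxy-3-oxopropyl)-2-[(1R,6S)-7-oxabicyclo[4.1.0]hept-3-en-1-yl]-2,3-dihydro-1-benzofuran-3-carboxylate | COc1cc(CCC(=O)OC)cc2c1O[C@H]([C@@]13CC=CC[C@@H]1O3)[C@H]2C(=O)OC | intermediate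
11 | (1S)-1-[(2S,3R)-3-(hydroxymethyl)-5-(3-hydroxypropyl)-7-methoxy-2,3-dihydro-1-benzofuran-2-yl]cyclohex-3-en-1-ol | COc1cc(CCCO)cc2c1O[C@H]([C@]1(O)CCC=CC1)[C@H]2CO | intermediate
12 | (1S,3S,6R)-3-[(2S,3R)-3-(hydroxymethyl)-5-(3-hydroxypropyl)-7-methoxy-2,3-dihydro-1-benzofuran-2-yl]-7-oxabicyclo[4.1.0]heptan-3-ol | COc1cc(CCCO)cc2c1O[C@H]([C@]1(O)CC[C@H]3O[C@H]3C1)[C@H]2CO | intermediate
13 | (1S,3S,4S)-1-[(2S,3R)-3-(hydroxymethyl)-5-(3-hydroxypropyl)-7-methoxy-2,3-dihydro-1-benzofuran-2-yl]-4-methoxycyclohexane-1,3-diol | COc1cc(CCCO)cc2c1O[C@H]([C@]1(O)CC[C@H](OC)[C@@H](O)C1)[C@H]2CO | target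

## Summary

Total steps: 10. Longest linear sequence: 8 (steps 1, 2, 5–10, or equally 3–10).

Steps most likely to fail:

1. **Step 6 (Mitsunobu closure).** The activated carbinol is allylic to a skipped diene and β to an enolisable α-aryl ester, so E1cB dehydration or 1,4-elimination with aromatisation can compete. Fallback: reverse the bond order. Etherify phenol 7 with primary alcohol 2 (no stereocentre), do diazo transfer on the arylacetate, and forge C2–C3 by Rh2(R-PTTL)4-catalysed intramolecular C–H insertion, then epimerise C3 to trans.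
2. **Step 5 (asymmetric boron aldol).** The free ortho-phenol and the sensitive enal 3 may erode conversion, dr or ee, and the sense of induction for this substrate is not established. Fallback: use a covalent auxiliary. Run an Evans MgCl2/TMSCl anti-aldol on the O-silyl arylacetyl oxazolidinone; the auxiliary is then removed reductively in step 8.
3. **Step 7 (Shi epoxidation).** Over-oxidation of the second alkene or poor face selectivity next to the C2 stereocentre is possible. Fallback: set C1' before coupling. Apply Sharpless asymmetric epoxidation to achiral allylic alcohol 2, oxidise to the epoxy aldehyde, and carry the epoxide through the aldol, Mitsunobu and LiAlH4 steps.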